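Ring B (C1 aryl-bearing, C2 and C3 methyl-bearing, C4 methylene, fusion carbons C4a and C8a) is disconnected as the one-carbon homologue of a 3-aryl-2-methylindan-1-one. The methylene C4 is inserted between C4a, the fusion carbon of the dimethoxybenzo ring A that lies para to a methoxy group, and the carbonyl carbon, which becomes C3. A Lewis-acid-promoted (trimethylsilyl)diazomethane homologation with migration of this electron-rich aryl carbon forms C3–C4 and C4–C4a and enlarges the five-membered ring to ring B in one operation, leaving a C3 ketone as the handle for the last methyl group. The precursor is enantioenriched trans-(2S,3R)-3-(3,4-dimethoxyphenyl)-5,6-dimethoxy-2-methylindan-1-one, which already carries C1 and C2.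

Key step: step 5

Assumption: the facial sense of the CuH reduction of this indenone is taken to be (3R) with (R)-DTBM-SEGPHOS; the antipodal ligand is to be used if a test run shows the opposite sense.

Step 1
Reactants: 1 3',4'-dimethoxypropiophenone; 2 veratraldehyde (3,4-dimethoxybenzaldehyde)
Product: 3 (E)-1,3-bis(3,4-dimethoxyphenyl)-2-methylprop-2-en-1-one
Conditions: KOH, EtOH, 60 °C
Reagents that add atoms: none
Why: Claisen–Schmidt (crossed aldol) condensation of the propiophenone enolate with the non-enolisable aldehyde, followed by dehydration, should give the conjugated (E)-enone.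

Step 2
Reactants: 3 (E)-1,3-bis(3,4-dimethoxyphenyl)-2-methylprop-2-en-1-one
Product: 4 rac-trans-3-(3,4-dimethoxyphenyl)-5,6-dimethoxy-2-methylindan-1-one
Conditions: CF3CO2H, 120 °C (sealed tube)
Reagents that add atoms: none
Why: Nazarov cyclisation of the O-protonated aryl vinyl ketone should close onto the ring carbon para to the 3'-methoxy group (5,6-dimethoxy pattern), and acid-mediated enol–keto equilibration should leave the 2-methyl and 3-aryl groups mainly trans, racemic at this stage.

Step 3
Reactants: 4 rac-trans-3-(3,4-dimethoxyphenyl)-5,6-dimethoxy-2-methylindan-1-one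
Product: 5 3-(3,4-dimethoxyphenyl)-5,6-dimethoxy-2-methyl-1H-inden-1-one
Conditions: DDQ, 1,4-dioxane, reflux
Reagents that add atoms: none
Why: DDQ dehydrogenation by hydride abstraction from the doubly benzylic C3–H and loss of the C2 proton should give the indenone, which erases both stereocentres so that they can be reset under catalyst control.

Step 4
Reactants: 5 3-(3,4-dimethoxyphenyl)-5,6-dimethoxy-2-methyl-1H-inden-1-one
Product: 8 (2S,3R)-3-(3,4-dimethoxyphenyl)-5,6-dimethoxy-2-methylindan-1-one, via silyl enol ether 6 (not isolated), via cis-indanone 7 (not isolated)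
Conditions: Cu(OAc)2·H2O (cat.), (R)-DTBM-SEGPHOS (cat.), (EtO)2MeSiH, toluene, 0 °C to rt; then K2CO3 (cat.), MeOH, rt
Reagents that add atoms: none
Why: Asymmetric CuH conjugate reduction should deliver hydride to one face of the β-carbon under ligand control (setting the aryl-bearing centre), the copper enolate is trapped as the silyl enol ether so that the ketone is not reduced further, and basic methanolysis protonates and equilibrates C2 so that the methyl group settles trans to the fixed 3-aryl group.

Step 5
Reactants: 8 (2S,3R)-3-(3,4-dimethoxyphenyl)-5,6-dimethoxy-2-methylindan-1-one; 9 (trimethylsilyl)diazomethane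
Product: 11 (3S,4R)-4-(3,4-dimethoxyphenyl)-6,7-dimethoxy-3-methyl-3,4-dihydronaphthalen-2(1H)-one (target numbering: ketone at C3, C1 aryl and C2 methyl trans), via α-silyl ketone 10 (not isolated)
Conditions: BF3·OEt2, CH2Cl2, −78 to −20 °C; then 1 M HCl, THF, rt
Reagents that add atoms: (trimethylsilyl)diazomethane (compound 9), C[Si](C)(C)C=[N+]=[N-]
Why: BF3 activates the indanone carbonyl, the nucleophilic diazo carbon of 9 adds to it (forming C3–C4), and in the resulting β-oxido diazonium betaine the aryl carbon C7a of the indanone (C4a of the target) shifts to the diazo carbon anti to the departing N2 (forming C4–C4a); this is the known Lewis-acid-promoted diazoalkane homologation of 1-indanones to 2-tetralones, a Tiffeneau–Demjanov-type 1,2-shift. Ring B is therefore closed not by an end-to-end cyclisation but by enlargement of the five-membered ketone through this 1,2-aryl shift. No lasting stereocentre is created: the silyl-bearing carbon of 10 becomes the C4 methylene on protodesilylation, C1 is not enolisable, and C2, although α to the old and the new carbonyl group, already sits in the thermodynamically preferred trans arrangement. The step needs migration of the aryl carbon rather than the secondary alkyl carbon C2; this should be secured by the high migratory aptitude of the electron-rich aryl carbon, whose para methoxy group (on C7) stabilises the bridged transition state, and by the bulky Me3Si group, which favours migration of the less hindered substituent. The α-silyl ketone is hindered and readily enolised, which should prevent a second homologation.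

Step 6
Reactants: 11 (3S,4R)-4-(3,4-dimethoxyphenyl)-6,7-dimethoxy-3-methyl-3,4-dihydronaphthalen-2(1H)-one
Product: 12 (1R,2S)-1-(3,4-dimethoxyphenyl)-6,7-dimethoxy-2-methyl-3-methylidene-1,2,3,4-tetrahydronaphthalene
Conditions: Zn, CH2Br2, TiCl4, THF/CH2Cl2, 0 °C to rt
Reagents that add atoms: dibromomethane, BrCBr
Why: Takai–Lombardo methylenation with the non-basic gem-dimetallic methylene reagent should convert the TiCl4-activated ketone into the exocyclic alkene without enolising the β-tetralone or epimerising C2.

Step 7
Reactants: 12 (1R,2S)-1-(3,4-dimethoxyphenyl)-6,7-dimethoxy-2-methyl-3-methylidene-1,2,3,4-tetrahydronaphthalene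
Product: 13 (1R,2R,3S)-1-(3,4-dimethoxyphenyl)-6,7-dimethoxy-2,3-dimethyl-1,2,3,4-tetrahydronaphthalene (all-trans; the target)
Conditions: Mn(dpm)3 (cat.), PhSiH3, t-BuOOH, i-PrOH, rt
Reagents that add atoms: none
Why: Metal-hydride hydrogen-atom-transfer hydrogenation should give a hydrogen atom to the terminal CH2 to form the tertiary C3 radical, which is quenched on its axial face in the all-equatorial half-chair, so that the new methyl group ends up equatorial and trans to the C2 methyl, i.e. (3S).

Compound list
1 | 3',4'-dimethoxypropiophenone | CCC(=O)c1ccc(OC)c(OC)c1 | starting material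
2 | veratraldehyde (3,4-dimethoxybenzaldehyde) | COc1ccc(C=O)cc1OC | starting material
3 | (E)-1,3-bis(3,4-dimethoxyphenyl)-2-methylprop-2-en-1-one | COc1ccc(/C=C(\C)C(=O)c2ccc(OC)c(OC)c2)cc1OC | intermediate
4 | rac-trans-3-(3,4-dimethoxyphenyl)-5,6-dimethoxy-2-methylindan-1-one (racemate, both enantiomers written) | COc1ccc([C@@H]2c3cc(OC)c(OC)cc3C(=O)[C@H]2C)cc1OC.COc1ccc([C@H]2c3cc(OC)c(OC)cc3C(=O)[C@@H]2C)cc1OC | intermediate
5 | 3-(3,4-dimethoxyphenyl)-5,6-dimethoxy-2-methyl-1H-inden-1-one | COc1ccc(C2=C(C)C(=O)c3cc(OC)c(OC)cc32)cc1OC | intermediate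
6 | {[(1R)-1-(3,4-dimethoxyphenyl)-5,6-dimethoxy-2-methyl-1H-inden-3-yl]oxy}diethoxy(methyl)silane (silyl enol ether, not isolated) | CCO[Si](C)(OCC)OC1=C(C)[C@H](c2ccc(OC)c(OC)c2)c2cc(OC)c(OC)cc12 | intermediate
7 | (2R,3R)-3-(3,4-dimethoxyphenyl)-5,6-dimethoxy-2-methylindan-1-one (cis C2 epimer from kinetic protonation, not isolated) | COc1ccc([C@@H]2c3cc(OC)c(OC)cc3C(=O)[C@@H]2C)cc1OC | intermediate
8 | (2S,3R)-3-(3,4-dimethoxyphenyl)-5,6-dimethoxy-2-methylindan-1-one (trans) | COc1ccc([C@@H]2c3cc(OC)c(OC)cc3C(=O)[C@H]2C)cc1OC | intermediate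
9 | (trimethylsilyl)diazomethane | C[Si](C)(C)C=[N+]=[N-] | starting material
10 | (3S,4R)-4-(3,4-dimethoxyphenyl)-6,7-dimethoxy-3-methyl-1-(trimethylsilyl)-3,4-dihydronaphthalen-2(1H)-one (silicon on the inserted carbon, configuration there undefined, not isolated) | COc1ccc([C@@H]2c3cc(OC)c(OC)cc3C([Si](C)(C)C)C(=O)[C@H]2C)cc1OC | intermediate
11 | (3S,4R)-4-(3,4-dimethoxyphenyl)-6,7-dimethoxy-3-methyl-3,4-dihydronaphthalen-2(1H)-one | COc1ccc([C@@H]2c3cc(OC)c(OC)cc3CC(=O)[C@H]2C)cc1OC | intermediate
12 | (1R,2S)-1-(3,4-dimethoxyphenyl)-6,7-dimethoxy-2-methyl-3-methylidene-1,2,3,4-tetrahydronaphthalene | COc1ccc([C@@H]2c3cc(OC)c(OC)cc3CC(=C)[C@H]2C)cc1OC | intermediate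
13 | (1R,2R,3S)-1-(3,4-dimethoxyphenyl)-6,7-dimethoxy-2,3-dimethyl-1,2,3,4-tetrahydronaphthalene | COc1ccc([C@@H]2c3cc(OC)c(OC)cc3C[C@H](C)[C@H]2C)cc1OC | target

Total step count: 7. Longest linear sequence: 7 steps (1 to 13; 2 and 9 enter as single building blocks).

Steps most likely to fail

Step 5. The secondary alkyl carbon C2 may migrate instead of the aryl carbon, addition to the para-methoxy-deactivated aryl ketone may be sluggish, or epoxide formation may compete. The same C4 insertion can then be reached by oxidative rearrangement of the derived styrene. Setting out from 8, Wittig methylenation (Ph3PCH3Br, KOt-Bu, THF) would give (1R,2S)-1-(3,4-dimethoxyphenyl)-5,6-dimethoxy-2-methyl-3-methylidene-2,3-dihydro-1H-indene F1. Treatment with PhI(OH)OTs in aqueous MeOH should add methanol at the benzylic carbon and shift the aryl carbon to the exocyclic CH2 with loss of iodobenzene. Hydrolysis of the resulting oxocarbenium ion comes back to the route at 11. The migration terminus is fixed in this variant, and aryl participation is the known course for 1-methylenebenzocycloalkanes.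

Step 4. The tetrasubstituted enone may react slowly, may be reduced at the carbonyl group, or may be attacked with insufficient facial selectivity. The stereocentre can then be set by reagent-controlled carbonyl reduction and relayed to C3. Setting out from 5, Corey–Bakshi–Shibata reduction (Me-CBS with its handedness selected for the (1R) alcohol, BH3·SMe2, THF; sense to be confirmed on a test scale) would give (1R)-3-(3,4-dimethoxyphenyl)-5,6-dimethoxy-2-methyl-1H-inden-1-ol F2. An amine-mediated suprafacial 1,3-proton shift (DABCO, Et3N, THF, 60 °C) should move the carbinol hydrogen to the same face of the aryl-bearing carbon. Tautomerisation of the enol and equilibration at C2 bring the material back at 8.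

Step 7. The second hydrogen-atom transfer may show poor facial selectivity, or the exocyclic alkene may isomerise into conjugation with ring A before it is reduced. C3 can then be set by equilibration of a carbonyl derivative. Setting out from 12, hydroboration–oxidation (BH3·THF; then H2O2, NaOH) would give [(3S,4R)-4-(3,4-dimethoxyphenyl)-6,7-dimethoxy-3-methyl-1,2,3,4-tetrahydronaphthalen-2-yl]methanol F3 as a mixture at the new centre. Oxidation (Dess–Martin periodinane) followed by DBU should give the equatorial (2S,3S,4R)-4-(3,4-dimethoxyphenyl)-6,7-dimethoxy-3-methyl-1,2,3,4-tetrahydronaphthalene-2-carbaldehyde F4. Wolff–Kishner reduction (N2H4·H2O, KOH, diethylene glycol, heat) through the hydrazone of this aldehyde F5 would turn the formyl group into the methyl group and come back at 13.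

Further compounds
F1 | step 5 | (1R,2S)-1-(3,4-dimethoxyphenyl)-5,6-dimethoxy-2-methyl-3-methylidene-2,3-dihydro-1H-indene | COc1ccc([C@@H]2c3cc(OC)c(OC)cc3C(=C)[C@H]2C)cc1OC
F2 | step 4 | (1R)-3-(3,4-dimethoxyphenyl)-5,6-dimethoxy-2-methyl-1H-inden-1-ol | O[C@@H]1C(C)=C(c2ccc(OC)c(OC)c2)c2cc(OC)c(OC)cc21
F3 | step 7 | [(3S,4R)-4-(3,4-dimethoxyphenyl)-6,7-dimethoxy-3-methyl-1,2,3,4-tetrahydronaphthalen-2-yl]methanol (epimers at the hydroxymethyl-bearing carbon) | COc1ccc([C@@H]2c3cc(OC)c(OC)cc3CC(CO)[C@H]2C)cc1OC
F4 | step 7 | (2S,3S,4R)-4-(3,4-dimethoxyphenyl)-6,7-dimethoxy-3-methyl-1,2,3,4-tetrahydronaphthalene-2-carbaldehyde | COc1ccc([C@@H]2c3cc(OC)c(OC)cc3C[C@H](C=O)[C@H]2C)cc1OC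
F5 | step 7 | hydrazone of (2S,3S,4R)-4-(3,4-dimethoxyphenyl)-6,7-dimethoxy-3-methyl-1,2,3,4-tetrahydronaphthalene-2-carbaldehyde | COc1ccc([C@@H]2c3cc(OC)c(OC)cc3C[C@H](C=NN)[C@H]2C)cc1OC
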